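**Plan**

1. Cuts: (i) ten O–CH3 bonds and the Z-CH=CH, taken back to C≡C; (ii) C2'–C3' of the eastern dihydrobenzofuran, taken back to a diaryl carbene at C3' and the O–CH2 of a 4-methoxybenzyl ether on ring C; (iii) C(sp)–C5 of ring D (Sonogashira union); (iv) C7–aryl, C7–ring A and the C8–C7 one-carbon homologation (seven-membered ring); (v) C2–C3 of the western dihydrobenzofuran (same insertion on a small bromide).
2. Forward order of rings: western dihydrobenzofuran, then the seven-membered ring, then union through the alkyne, then the eastern dihydrobenzofuran as the last ring; demethylation and semi-hydrogenation follow.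
3. Feature behind the key event: C3' is a diarylmethine between ring C and ring E, so it can be a carbene with two aryl donors. C2' is an oxygen-bound benzylic CH carrying a 4-oxyphenyl ring, so it can begin as the hydridic CH2 of a 4-methoxybenzyl ether on O1', placed 1,5 to C3'. Every atom of that ether stays in the skeleton and only N2 leaves.
4. Helper: the linker is carried as a diarylalkyne, expected to be inert to the carbene, to BF3 and to BBr3, and is brought to the Z-alkene in the last step.
5. Stereochemistry: C3 and C3' come from the chiral dirhodium carboxylate; C2 and C2' from acid equilibration to the trans isomers; C7 and C8 from C3, through the convex face of the folded seven-membered ring and anti to ring D.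

Key step: step 16

Labels used in the names: western 2,3-dihydro-1-benzofuran = O1, C2, C3 and benzo ring B (C3a–C7a). Ring A = the 3,5-dioxygenated phenyl on C3. "W" = the western tetracycle in its methyl ether form: 6-methoxy-2-(4-methoxyphenyl)-2,3-dihydro-1-benzofuran with ring A (3,5-dimethoxyphenyl) on C3, in which C4 of ring B and C2 of ring A are joined through C8 (on ring B) and C7 (on ring A); this closes the seven-membered ring C3–C3a–C4–C8–C7–C2(A)–C1(A), and the parent has C7H2–C8H2. Ring D = the 2-oxygenated phenyl on C8, linker on its C5. Eastern 2,3-dihydro-1-benzofuran = O1', C2', C3' and benzo ring C (linker on C4', oxygen on C6'). Ring E = the 3,5-dioxygenated phenyl on C3'. Target configuration: 2S,3S,7S,8R,2'S,3'S.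

PTAD = (1-adamantyl)(N-phthalimido)acetate; Rh2(S-PTAD)4 is the dirhodium tetracarboxylate of the S ligand.

Assumption (remark on the chemistry): Rh2(S-PTAD)4 is taken to deliver the 3S and 3'S insertion products; if the sense of induction is the opposite, Rh2(R-PTAD)4 is used in steps 5 and 16 with nothing else changed.

**Route**

Step 1
Reactants: 1 1-bromo-3,5-dimethoxybenzene; 2 3,5-dimethoxybenzoyl chloride
Product: 3 (2-bromo-4,6-dimethoxyphenyl)(3,5-dimethoxyphenyl)methanone
Conditions: AlCl3 (1.2 equiv), CH2Cl2, 0 °C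
Reagents that add atoms: none
Why: Friedel–Crafts acylation should occur at C2 of 1, para to one methoxy group and ortho to the other, because the position between the two methoxy groups is the more hindered one.

Step 2
Reactants: 3 (2-bromo-4,6-dimethoxyphenyl)(3,5-dimethoxyphenyl)methanone
Product: 4 (2-bromo-6-hydroxy-4-methoxyphenyl)(3,5-dimethoxyphenyl)methanone
Conditions: BCl3 (1.2 equiv), CH2Cl2, −78 → 0 °C; H2O
Reagents that add atoms: none
Why: Chelation-directed ether cleavage: BCl3 bound to the ketone oxygen can reach only the methoxy group ortho to the carbonyl, so the three methoxy groups that cannot chelate should stay.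

Step 3
Reactants: 4 (2-bromo-6-hydroxy-4-methoxyphenyl)(3,5-dimethoxyphenyl)methanone; 5 4-methoxybenzyl chloride
Product: 6 {2-bromo-4-methoxy-6-[(4-methoxyphenyl)methoxy]phenyl}(3,5-dimethoxyphenyl)methanone
Conditions: K2CO3, n-Bu4NI (cat.), DMF, 60 °C
Reagents that add atoms: none
Why: Williamson etherification of the phenoxide; the 4-methoxybenzyl group is not a protecting group here but the future C2 (or C2') with its 4-oxyphenyl ring.

Step 4
Reactants: 6 {2-bromo-4-methoxy-6-[(4-methoxyphenyl)methoxy]phenyl}(3,5-dimethoxyphenyl)methanone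
Product: 7 hydrazone of 6 (E/Z mixture)
Conditions: N2H4·H2O (excess), AcOH (cat.), EtOH, 80 °C, sealed vessel, no copper
Reagents that add atoms: hydrazine monohydrate, NN.O
Why: Acid-catalysed condensation of hydrazine with the diaryl ketone, where excess reagent and heat should overcome the two ortho substituents and the absence of a metal keeps the aryl bromide from N-arylation.

Step 5
Reactants: 7 hydrazone of 6
Product: 9 (2R,3S)-4-bromo-3-(3,5-dimethoxyphenyl)-6-methoxy-2-(4-methoxyphenyl)-2,3-dihydro-1-benzofuran (cis), via diaryldiazomethane 8 (not isolated)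
Conditions: MnO2, CH2Cl2, 0 °C; filter; Rh2(S-PTAD)4 (1 mol %), CH2Cl2, −20 → 0 °C
Reagents that add atoms: none
Why: Dehydrogenation of the hydrazone gives the diaryldiazomethane, whose dirhodium carbene (two aryl donors) inserts into the O–CH2 bond lying 1,5 to it; the chiral carboxylate ligands select the carbene face and set C3 (S), and the compact insertion geometry places the two aryl groups cis (C2 R).

Step 6
Reactants: 9 cis-(2R,3S)-bromide
Product: 10 (2S,3S)-4-bromo-3-(3,5-dimethoxyphenyl)-6-methoxy-2-(4-methoxyphenyl)-2,3-dihydro-1-benzofuran (trans)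
Conditions: BF3·OEt2 (0.3 equiv), CH2Cl2, 0 °C → rt
Reagents that add atoms: none
Why: BF3 on O1 should let the O1–C2 bond ionise reversibly to the 4-methoxybenzylic cation, and reclosure gives the more stable 2,3-trans isomer (C2 S) while C3 is not touched.

Step 7
Reactants: 10 trans-(2S,3S)-bromide; 11 5-bromo-2-methoxybenzaldehyde
Product: 13 (5-bromo-2-methoxyphenyl)[(2S,3S)-3-(3,5-dimethoxyphenyl)-6-methoxy-2-(4-methoxyphenyl)-2,3-dihydro-1-benzofuran-4-yl]methanol as both carbinol epimers, via aryllithium 12 (not isolated)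
Conditions: n-BuLi (1.05 equiv), THF, −78 °C; then 11, −78 → −20 °C; H2O
Reagents that add atoms: none
Why: Bromine–lithium exchange at −78 °C is faster than deprotonation at C2 or C3, and the aryllithium adds to the aldehyde before it can exchange with the second aryl bromide; the new carbinol centre is removed in step 8.

Step 8
Reactants: 13 diaryl carbinol
Product: 14 (5-bromo-2-methoxyphenyl)[(2S,3S)-3-(3,5-dimethoxyphenyl)-6-methoxy-2-(4-methoxyphenyl)-2,3-dihydro-1-benzofuran-4-yl]methanone
Conditions: MnO2 (activated, excess), CH2Cl2, 40 °C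
Reagents that add atoms: none
Why: Oxidation of a doubly benzylic alcohol by MnO2, which leaves ethers, the aryl bromide and the benzylic C–H bonds of the dihydrofuran alone.

Step 9
Reactants: 14 diaryl ketone
Product: 15 (2S,3S)-4-[2-(5-bromo-2-methoxyphenyl)oxiran-2-yl]-3-(3,5-dimethoxyphenyl)-6-methoxy-2-(4-methoxyphenyl)-2,3-dihydro-1-benzofuran (both epimers at the oxirane carbon)
Conditions: Me3SI, KOtBu, DMSO/THF, 0 °C → rt
Reagents that add atoms: trimethylsulfonium iodide, C[S+](C)C.[I-]
Why: Corey–Chaykovsky epoxidation, in which the small sulfonium methylide should add even to this ortho-substituted diaryl ketone; the configuration of the new quaternary carbon is of no consequence because it is lost in step 10.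

Step 10
Reactants: 15 diaryl oxirane
Product: 18 (2S,3S)-8-(5-bromo-2-methoxyphenyl)-7,8-didehydro-W, via diarylacetaldehyde 16 (not isolated), via seven-ring carbinol 17 (not isolated)
Conditions: ZnI2 (0.2 equiv), benzene, rt; then TsOH·H2O (0.2 equiv), 4 Å MS, 60 °C
Reagents that add atoms: none
Why: Meinwald rearrangement (1,2-hydride shift) gives the diarylacetaldehyde, whose protonated carbonyl is attacked by C2 of ring A (ortho to one methoxy group, para to the other) in a 7-exo-trig Friedel–Crafts hydroxyalkylation, and dehydration gives the styrene conjugated with ring A; C8 becomes sp2, so the labile centre of 16 does not matter.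

Step 11
Reactants: 18 seven-ring alkene; 19 anisole
Product: 20 (2S,3S,7S,8R)-8-(5-bromo-2-methoxyphenyl)-7-(4-methoxyphenyl)-W (western bromide)
Conditions: TfOH (0.1 equiv), anisole/CH2Cl2, −40 → 0 °C
Reagents that add atoms: none
Why: Acid-catalysed hydroarylation (Friedel–Crafts alkylation of anisole by a protonated styrene): reversible protonation at C8 gives the C7 cation stabilised by the ortho and para methoxy groups of ring A, and anisole should attack through its para carbon on the convex face of the folded seven-membered ring (the face of the pseudo-axial H on C3) and anti to ring D, which fixes C7 (S) and C8 (R) together.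

Step 12
Reactants: 6 bromo ketone ether; 21 ethynyl(trimethyl)silane
Product: 22 {4-methoxy-2-[(4-methoxyphenyl)methoxy]-6-[(trimethylsilyl)ethynyl]phenyl}(3,5-dimethoxyphenyl)methanone
Conditions: PdCl2(PPh3)2 (5 mol %), CuI (10 mol %), Et3N/THF, 65 °C
Reagents that add atoms: none
Why: Sonogashira coupling at an aryl bromide that is activated for oxidative addition by the ortho carbonyl group.

Step 13
Reactants: 22 silylalkyne ketone
Product: 23 {2-ethynyl-4-methoxy-6-[(4-methoxyphenyl)methoxy]phenyl}(3,5-dimethoxyphenyl)methanone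
Conditions: K2CO3 (0.2 equiv), MeOH/THF, rt
Reagents that add atoms: none
Why: Methanolysis of the C(sp)–Si bond under mild base, to which the ketone and the ethers are inert.

Step 14
Reactants: 20 western bromide; 23 terminal alkyne ketone
Product: 24 {2-[(4-methoxy-3-{(2S,3S,7S,8R)-7-(4-methoxyphenyl)-W-8-yl}phenyl)ethynyl]-4-methoxy-6-[(4-methoxyphenyl)methoxy]phenyl}(3,5-dimethoxyphenyl)methanone
Conditions: PdCl2(MeCN)2 (5 mol %), XPhos (15 mol %), Cs2CO3, MeCN, 80 °C
Reagents that add atoms: none
Why: Copper-free Sonogashira coupling, where the bulky electron-rich biaryl phosphine should allow oxidative addition at the electron-rich but unhindered bromide of ring D and the absence of copper avoids alkyne homocoupling.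

Step 15
Reactants: 24 alkyne-linked ketone
Product: 25 hydrazone of 24 (E/Z mixture)
Conditions: N2H4·H2O (excess), AcOH (cat.), EtOH/THF, 70 °C, argon
Reagents that add atoms: hydrazine monohydrate, NN.O
Why: Condensation as in step 4, made easier by the small linear alkynyl group in place of bromine; exclusion of air and metals keeps the hydrazone from adding to the alkyne and keeps diimide from forming.

Step 16
Reactants: 25 hydrazone of 24
Product: 27 (2S,3S,7S,8R,2'R,3'S)-decamethyl ether of the alkyne analogue of the target, eastern dihydrobenzofuran cis, via diaryldiazomethane 26 (not isolated)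
Conditions: MnO2, CH2Cl2, 0 °C; filter; Rh2(S-PTAD)4 (2 mol %), CH2Cl2, −40 → 0 °C
Reagents that add atoms: none
Why: MnO2 dehydrogenates the hydrazone to the diaryldiazomethane 26, which loses N2 on Rh2(S-PTAD)4 to give a dirhodium carbene flanked by two aryl donors (ring C and ring E) and no acceptor; this carbene takes the hydridic hydrogen of the O–CH2 of the 4-methoxybenzyl ether held 1,5 to it, and the C2'–C3' bond forms in the same compact transition state. The closest known reaction type is the enantioselective intramolecular C–H insertion of diaryl (donor/donor) carbenes into benzyl aryl ethers to give 2,3-diaryl-2,3-dihydrobenzofurans. The eastern five-membered ring is closed by C–C bond formation, a 1,5-insertion through a five-membered transition state made of C3', C3a', C7a', O1' and C2'. C3' (S) is set by the chiral carboxylate ligands, which select the face of the carbene, and C2' follows as the cis (R) centre from the geometry of the insertion, while the four western stereocentres are remote and should not compete with the catalyst. The step needs chemoselectivity for this ether C–H over the ortho alkyne and over all other benzylic C–H bonds: only this CH2 is both 1,5 to the carbene and activated by an oxygen and a 4-methoxyphenyl group, attack on the alkyne would demand a four-membered ring or a bent cyclic vinyl carbene, and a carbene with two donors is too weakly electrophilic for ylide formation or cyclopropenation.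

Step 17
Reactants: 27 cis-(2'R,3'S) insertion product
Product: 28 (2S,3S,7S,8R,2'S,3'S)-decamethyl ether of the alkyne analogue of the target, both dihydrobenzofurans trans
Conditions: BF3·OEt2 (0.3 equiv), CH2Cl2, −20 → 0 °C
Reagents that add atoms: none
Why: Reversible ionisation of the O1'–C2' bond to the 4-methoxybenzylic cation and reclosure gives the more stable trans isomer (C2' S) with C3' untouched; the western dihydrofuran is already trans, and an aprotic Lewis acid does not protonate the alkyne.

Step 18
Reactants: 28 trans decamethyl ether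
Product: 29 alkyne analogue of the target with ten free hydroxyl groups (2S,3S,7S,8R,2'S,3'S)
Conditions: BBr3 (30 equiv), CH2Cl2, −78 °C → rt; ice/H2O
Reagents that add atoms: none
Why: BBr3 cleaves all ten aryl methyl ethers by O-complexation and bromide attack at methyl; the diarylalkyne offers no acid-labile stilbene C=C, and both dihydrobenzofurans are already at their thermodynamic trans configuration, so reversible O–C2 ionisation should not change them.

Step 19
Reactants: 29 alkyne decaphenol
Product: 30 CNP0266373.3 (target)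
Conditions: H2 (1 atm), Pd/CaCO3 poisoned with Pb(OAc)2, quinoline, EtOAc/MeOH, rt, dark, stopped after one equivalent of H2
Reagents that add atoms: none
Why: Lindlar semi-hydrogenation adds H2 syn across the alkyne on the poisoned palladium surface and stops at the Z-alkene, and no acid or base that could isomerise or cyclise the Z-stilbene is present.

**Compound list**

1 | 1-bromo-3,5-dimethoxybenzene | COc1cc(OC)cc(Br)c1 | starting material
2 | 3,5-dimethoxybenzoyl chloride | COc1cc(OC)cc(C(Cl)=O)c1 | starting material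
3 | (2-bromo-4,6-dimethoxyphenyl)(3,5-dimethoxyphenyl)methanone | COc1cc(OC)c(C(=O)c2cc(OC)cc(OC)c2)c(Br)c1 | intermediate
4 | (2-bromo-6-hydroxy-4-methoxyphenyl)(3,5-dimethoxyphenyl)methanone | COc1cc(O)c(C(=O)c2cc(OC)cc(OC)c2)c(Br)c1 | intermediate
5 | 4-methoxybenzyl chloride | COc1ccc(CCl)cc1 | starting material
6 | {2-bromo-4-methoxy-6-[(4-methoxyphenyl)methoxy]phenyl}(3,5-dimethoxyphenyl)methanone | COc1ccc(COc2cc(OC)cc(Br)c2C(=O)c2cc(OC)cc(OC)c2)cc1 | intermediate
7 | hydrazone of 6 (E/Z mixture) | COc1ccc(COc2cc(OC)cc(Br)c2C(=NN)c2cc(OC)cc(OC)c2)cc1 | intermediate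
8 | 1-bromo-2-[diazo(3,5-dimethoxyphenyl)methyl]-5-methoxy-3-[(4-methoxyphenyl)methoxy]benzene | COc1ccc(COc2cc(OC)cc(Br)c2C(=[N+]=[N-])c2cc(OC)cc(OC)c2)cc1 | intermediate
9 | (2R,3S)-4-bromo-3-(3,5-dimethoxyphenyl)-6-methoxy-2-(4-methoxyphenyl)-2,3-dihydro-1-benzofuran (cis) | COc1ccc(cc1)[C@@H]1Oc2cc(OC)cc(Br)c2[C@@H]1c1cc(OC)cc(OC)c1 | intermediate
10 | (2S,3S)-4-bromo-3-(3,5-dimethoxyphenyl)-6-methoxy-2-(4-methoxyphenyl)-2,3-dihydro-1-benzofuran (trans) | COc1ccc(cc1)[C@H]1Oc2cc(OC)cc(Br)c2[C@@H]1c1cc(OC)cc(OC)c1 | intermediate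
11 | 5-bromo-2-methoxybenzaldehyde | COc1ccc(Br)cc1C=O | starting material
12 | [(2S,3S)-3-(3,5-dimethoxyphenyl)-6-methoxy-2-(4-methoxyphenyl)-2,3-dihydro-1-benzofuran-4-yl]lithium | COc1ccc(cc1)[C@H]1Oc2cc(OC)cc([Li])c2[C@@H]1c1cc(OC)cc(OC)c1 | intermediate
13 | (5-bromo-2-methoxyphenyl)[(2S,3S)-3-(3,5-dimethoxyphenyl)-6-methoxy-2-(4-methoxyphenyl)-2,3-dihydro-1-benzofuran-4-yl]methanol (both carbinol epimers) | COc1ccc(cc1)[C@H]1Oc2cc(OC)cc(C(O)c3cc(Br)ccc3OC)c2[C@@H]1c1cc(OC)cc(OC)c1 | intermediate
14 | (5-bromo-2-methoxyphenyl)[(2S,3S)-3-(3,5-dimethoxyphenyl)-6-methoxy-2-(4-methoxyphenyl)-2,3-dihydro-1-benzofuran-4-yl]methanone | COc1ccc(cc1)[C@H]1Oc2cc(OC)cc(C(=O)c3cc(Br)ccc3OC)c2[C@@H]1c1cc(OC)cc(OC)c1 | intermediate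
15 | (2S,3S)-4-[2-(5-bromo-2-methoxyphenyl)oxiran-2-yl]-3-(3,5-dimethoxyphenyl)-6-methoxy-2-(4-methoxyphenyl)-2,3-dihydro-1-benzofuran (both oxirane epimers) | COc1ccc(cc1)[C@H]1Oc2cc(OC)cc(C3(CO3)c3cc(Br)ccc3OC)c2[C@@H]1c1cc(OC)cc(OC)c1 | intermediate
16 | 2-(5-bromo-2-methoxyphenyl)-2-[(2S,3S)-3-(3,5-dimethoxyphenyl)-6-methoxy-2-(4-methoxyphenyl)-2,3-dihydro-1-benzofuran-4-yl]acetaldehyde (both epimers) | COc1ccc(cc1)[C@H]1Oc2cc(OC)cc(C(C=O)c3cc(Br)ccc3OC)c2[C@@H]1c1cc(OC)cc(OC)c1 | intermediate
17 | (2S,3S)-8-(5-bromo-2-methoxyphenyl)-W-7-ol (epimers at C7 and C8) | OC2c3c(OC)cc(OC)cc3[C@H]3c4c(cc(OC)cc4C2c2cc(Br)ccc2OC)O[C@@H]3c2ccc(OC)cc2 | intermediate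
18 | (2S,3S)-8-(5-bromo-2-methoxyphenyl)-7,8-didehydro-W | COc1ccc(Br)cc1C1=Cc2c(OC)cc(OC)cc2[C@H]2c3c1cc(OC)cc3O[C@@H]2c1ccc(OC)cc1 | intermediate
19 | anisole | COc1ccccc1 | starting material
20 | (2S,3S,7S,8R)-8-(5-bromo-2-methoxyphenyl)-7-(4-methoxyphenyl)-W (western bromide) | COc1ccc([C@H]2c3c(OC)cc(OC)cc3[C@H]3c4c(cc(OC)cc4[C@@H]2c2cc(Br)ccc2OC)O[C@@H]3c2ccc(OC)cc2)cc1 | intermediate
21 | ethynyl(trimethyl)silane | C#C[Si](C)(C)C | starting material
22 | {4-methoxy-2-[(4-methoxyphenyl)methoxy]-6-[(trimethylsilyl)ethynyl]phenyl}(3,5-dimethoxyphenyl)methanone | COc1ccc(COc2cc(OC)cc(C#C[Si](C)(C)C)c2C(=O)c2cc(OC)cc(OC)c2)cc1 | intermediate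
23 | {2-ethynyl-4-methoxy-6-[(4-methoxyphenyl)methoxy]phenyl}(3,5-dimethoxyphenyl)methanone | COc1ccc(COc2cc(OC)cc(C#C)c2C(=O)c2cc(OC)cc(OC)c2)cc1 | intermediate
24 | {2-[(4-methoxy-3-{(2S,3S,7S,8R)-7-(4-methoxyphenyl)-W-8-yl}phenyl)ethynyl]-4-methoxy-6-[(4-methoxyphenyl)methoxy]phenyl}(3,5-dimethoxyphenyl)methanone | COc1ccc([C@H]2c3c(OC)cc(OC)cc3[C@H]3c4c(cc(OC)cc4[C@@H]2c2cc(C#Cc4cc(OC)cc(OCc5ccc(OC)cc5)c4C(=O)c4cc(OC)cc(OC)c4)ccc2OC)O[C@@H]3c2ccc(OC)cc2)cc1 | intermediate
25 | hydrazone of 24 (E/Z mixture) | COc1ccc([C@H]2c3c(OC)cc(OC)cc3[C@H]3c4c(cc(OC)cc4[C@@H]2c2cc(C#Cc4cc(OC)cc(OCc5ccc(OC)cc5)c4C(=NN)c4cc(OC)cc(OC)c4)ccc2OC)O[C@@H]3c2ccc(OC)cc2)cc1 | intermediate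
26 | diaryldiazomethane from 25 (C=N2 in place of C=N–NH2) | COc1ccc([C@H]2c3c(OC)cc(OC)cc3[C@H]3c4c(cc(OC)cc4[C@@H]2c2cc(C#Cc4cc(OC)cc(OCc5ccc(OC)cc5)c4C(=[N+]=[N-])c4cc(OC)cc(OC)c4)ccc2OC)O[C@@H]3c2ccc(OC)cc2)cc1 | intermediate
27 | (2S,3S,7S,8R,2'R,3'S)-decamethyl ether of the alkyne analogue of the target, eastern dihydrobenzofuran cis | COc1ccc([C@H]2c3c(OC)cc(OC)cc3[C@H]3c4c(cc(OC)cc4[C@@H]2c2cc(C#Cc4cc(OC)cc5c4[C@H](c4cc(OC)cc(OC)c4)[C@H](c4ccc(OC)cc4)O5)ccc2OC)O[C@@H]3c2ccc(OC)cc2)cc1 | intermediate
28 | (2S,3S,7S,8R,2'S,3'S)-decamethyl ether of the alkyne analogue of the target, both dihydrobenzofurans trans | COc1ccc([C@H]2c3c(OC)cc(OC)cc3[C@H]3c4c(cc(OC)cc4[C@@H]2c2cc(C#Cc4cc(OC)cc5c4[C@H](c4cc(OC)cc(OC)c4)[C@@H](c4ccc(OC)cc4)O5)ccc2OC)O[C@@H]3c2ccc(OC)cc2)cc1 | intermediate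
29 | alkyne analogue of the target, ten free hydroxyl groups (2S,3S,7S,8R,2'S,3'S) | Oc1ccc([C@H]2c3c(O)cc(O)cc3[C@H]3c4c(cc(O)cc4[C@@H]2c2cc(C#Cc4cc(O)cc5c4[C@H](c4cc(O)cc(O)c4)[C@@H](c4ccc(O)cc4)O5)ccc2O)O[C@@H]3c2ccc(O)cc2)cc1 | intermediate
30 | CNP0266373.3, Z-alkene (2S,3S,7S,8R,2'S,3'S) | Oc1ccc([C@H]2c3c(O)cc(O)cc3[C@H]3c4c(cc(O)cc4[C@@H]2c2cc(/C=C\c4cc(O)cc5c4[C@H](c4cc(O)cc(O)c4)[C@@H](c4ccc(O)cc4)O5)ccc2O)O[C@@H]3c2ccc(O)cc2)cc1 | target

**Step count and risks**

Total step count: 19. Longest linear sequence: 17 (steps 1–11, then 14–19); steps 12 and 13 form the side branch from 6.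

Most likely to fail, in this order:

Step 16. The carbene, or the diazo group before it, may be intercepted by the ortho alkyne instead of reaching the ether C–H. Facial control by the catalyst may also be eroded by the second ortho substituent, and the hydrazone of step 15 may form slowly or add to the alkyne. The fallback closes the eastern ring before the union, on the alkyne-free bromide, which the route already makes. It sets out from 20: Sonogashira coupling with 21 (PdCl2(MeCN)2, XPhos, Cs2CO3, MeCN) should give the western silylalkyne F1, and K2CO3 in MeOH then gives the western terminal alkyne F2. F2 is coupled under the same copper-free conditions with the trans bromide 10, whose ring was closed in step 5 and equilibrated in step 6. This comes back to the route at 28. The price is a coupling at the hindered 4-bromide of 10, next to the C3 diarylmethine.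

Step 11. Protonation and arylation may show poor facial selectivity, anisole may add at C8 instead of C7, or a transiently ring-opened dihydrofuran cation may be trapped by anisole. The fallback attaches the aryl group first and closes the ring second. It sets out from 15: ZnI2 alone gives the aldehyde 16, which is isolated, and 4-methoxyphenylmagnesium bromide in THF at −78 °C adds to it to give the carbinol F3. BF3·OEt2 in CH2Cl2 at −78 °C then ionises F3 to the 4-methoxybenzylic cation, which ring A closes to the seven-membered ring. This should give 20 together with diastereomers at C7 and C8, to be separated by chromatography, and comes back to the route at 20.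

Step 18. During the ten-fold ether cleavage the Lewis acid may attack the alkyne (bromoboration, or hydroarylation by ring E) or open the dihydrofurans irreversibly. The fallback removes the alkyne before any Lewis acid is used. It sets out from 28: Lindlar semi-hydrogenation (H2, Pd/CaCO3 poisoned with Pb(OAc)2, quinoline) should give the Z-alkene decamethyl ether F4. The ethers are then cleaved with the milder iodide-assisted reagent BCl3/n-Bu4NI in CH2Cl2 at −78 → 0 °C, which comes back to the route at 30.

Further compounds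
F1 | step 16 | (2S,3S,7S,8R)-8-{2-methoxy-5-[(trimethylsilyl)ethynyl]phenyl}-7-(4-methoxyphenyl)-W | COc1ccc([C@H]2c3c(OC)cc(OC)cc3[C@H]3c4c(cc(OC)cc4[C@@H]2c2cc(C#C[Si](C)(C)C)ccc2OC)O[C@@H]3c2ccc(OC)cc2)cc1
F2 | step 16 | (2S,3S,7S,8R)-8-(5-ethynyl-2-methoxyphenyl)-7-(4-methoxyphenyl)-W | COc1ccc([C@H]2c3c(OC)cc(OC)cc3[C@H]3c4c(cc(OC)cc4[C@@H]2c2cc(C#C)ccc2OC)O[C@@H]3c2ccc(OC)cc2)cc1
F3 | step 11 | 2-(5-bromo-2-methoxyphenyl)-2-[(2S,3S)-3-(3,5-dimethoxyphenyl)-6-methoxy-2-(4-methoxyphenyl)-2,3-dihydro-1-benzofuran-4-yl]-1-(4-methoxyphenyl)ethanol (mixture of epimers at both new centres) | COc1ccc(cc1)[C@H]1Oc2cc(OC)cc(C(C(O)c3ccc(OC)cc3)c3cc(Br)ccc3OC)c2[C@@H]1c1cc(OC)cc(OC)c1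
F4 | step 18 | decamethyl ether of the target, Z-alkene (2S,3S,7S,8R,2'S,3'S) | COc1ccc([C@H]2c3c(OC)cc(OC)cc3[C@H]3c4c(cc(OC)cc4[C@@H]2c2cc(/C=C\c4cc(OC)cc5c4[C@H](c4cc(OC)cc(OC)c4)[C@@H](c4ccc(OC)cc4)O5)ccc2OC)O[C@@H]3c2ccc(OC)cc2)cc1
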